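**Retrosynthetic overview**

1. The target is a cis-fused daucane: ring A is the cyclopentane C1–C5, ring B the cycloheptane C1, C5–C10. The endgame is desilylation ⇐ double angeloylation ⇐ hydroxyl-directed epoxidation of a cyclohept-8-ene-6,10-diol.
2. Ring B is closed last, at C9–C10. C10 is an allylic carbinol held between the quaternary C1 (no α-hydrogen) and the C8=C9 bond hidden in the 8,9-epoxide, so C10(OH)–C9H=C8(CH3) is the retron of an intramolecular alkenyl–aldehyde (Nozaki–Hiyama–Kishi) coupling between a Z iodoalkene arm on C5 and a formyl group on C1.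
3. The arm (C6–C9 plus the C8 methyl) comes from chelate-controlled propargylation of a cis-fused lactol, then anti-methylalumination and iodination. C10 and the quaternary C1 come from a silicon-tethered radical cyclisation delivered from the C4 oxygen; C5 is funnelled to cis through the lactol.
4. Ring A is made first, by ring contraction of (R)-terpinen-4-ol (allylic hydroxylation, ozonolysis, aldol condensation). Its carbinol carbon becomes C4 with the isopropyl group, its methyl becomes the C1 methyl, and its alkene CH becomes C6.
5. Ring order: ring A (step 3), then ring B (step 11); the epoxide oxygen is added to the finished carbon skeleton (step 13).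

Key step: step 11

Numbering used throughout (daucane): C1 ring-fusion carbon with CH3; C2 CH–OH; C3 CH2; C4 C(OH)(iPr); C5 ring-fusion CH; C6 CH–O; C7 CH2; C8 C(CH3); C9 CH; C10 CH–O.
Reading of the SMILES: the ring fusion is cis (C1–CH3 and H5 syn). On ring A the 2-OH, 4-OH, C6 and C10 all lie on one face. On ring B the 6-O, the 10-O and the epoxide oxygen lie on the face of the angular methyl.
Assumption: commercial (R)-(−)-terpinen-4-ol is taken at high enantiomeric purity; if a lot is not, diol 2 (or a crystalline derivative of it) is the point to upgrade it.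

**Route**

Step 1
Reactants: 1 (R)-(−)-terpinen-4-ol
Product: 2 (1S,5S)-2-methyl-5-(propan-2-yl)cyclohex-2-ene-1,5-diol
Conditions: SeO2 (0.5 equiv), t-BuOOH, CH2Cl2, rt
Reagents that add atoms: selenium dioxide, O=[Se]=O (oxygen donor, re-oxidised in the flask); tert-butyl hydroperoxide, CC(C)(C)OO (terminal oxidant)
Why: Catalytic SeO2 allylic hydroxylation (ene reaction then [2,3]-sigmatropic shift) should oxidise the ring CH2 at the more substituted alkene terminus and deliver the oxygen pseudo-axially, that is cis to the axial tertiary hydroxyl (the same sense as limonene to trans-carveol), which sets C2.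

Step 2
Reactants: 2 (1S,5S)-2-methyl-5-(propan-2-yl)cyclohex-2-ene-1,5-diol
Product: 3 (1S,5S)-5-[(tert-butyldimethylsilyl)oxy]-4-methyl-1-(propan-2-yl)cyclohex-3-en-1-ol
Conditions: TBSCl, imidazole, DMF, 0 °C → rt
Reagents that add atoms: tert-butyldimethylsilyl chloride, CC(C)(C)[Si](C)(C)Cl
Why: Silylation of the secondary allylic hydroxyl is much faster than that of the hindered tertiary one, so the C2 oxygen is masked for the whole route and the C4 hydroxyl stays free (silyl ether protection, no stereocentre touched).

Step 3
Reactants: 3 (1S,5S)-5-[(tert-butyldimethylsilyl)oxy]-4-methyl-1-(propan-2-yl)cyclohex-3-en-1-ol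
Product: 5 (3S,5S)-3-[(tert-butyldimethylsilyl)oxy]-5-hydroxy-2-methyl-5-(propan-2-yl)cyclopent-1-ene-1-carbaldehyde, via keto aldehyde 4 (not isolated)
Conditions: O3, CH2Cl2/MeOH, −78 °C; Me2S; then Bn2NH·CF3CO2H (cat.), toluene, rt → 40 °C
Reagents that add atoms: ozone, [O-][O+]=O
Why: Ozonolysis cleaves the only alkene to a methyl ketone (C1) and an aldehyde (C6), and enamine catalysis by the secondary ammonium salt lets the aldehyde α-carbon C5 attack the ketone and dehydrate (intramolecular aldol condensation), which contracts the six-membered ring to ring A as the conjugated enal without touching C2 or C4.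

Step 4
Reactants: 5 (3S,5S)-3-[(tert-butyldimethylsilyl)oxy]-5-hydroxy-2-methyl-5-(propan-2-yl)cyclopent-1-ene-1-carbaldehyde
Product: 6 C4 (bromomethyl)dimethylsilyl ether of enal 5
Conditions: BrCH2SiMe2Cl, imidazole, DMAP (cat.), CH2Cl2, 0 °C → rt
Reagents that add atoms: (bromomethyl)chlorodimethylsilane, C[Si](C)(Cl)CBr
Why: Silyl ether formation at the tertiary allylic hydroxyl installs the bromomethylsilyl tether of a Nishiyama–Stork cyclisation on the C4 oxygen, which sits on the face of ring A to which C10 has to be delivered.

Step 5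
Reactants: 6 C4 (bromomethyl)dimethylsilyl ether of enal 5
Product: 7 siloxane-bridged aldehyde (C4–O–SiMe2–CH2–C1 bridge across ring A; formyl on C5 on the side of the bridge; 2-OTBS)
Conditions: Bu3SnH (slow addition), AIBN (cat.), benzene, 80 °C, 0.01 M
Reagents that add atoms: none
Why: The α-silylmethyl radical adds in the 6-endo mode to C1, the β-carbon of the enal (polarity-matched radical conjugate addition, Nishiyama–Stork cyclisation), so the C1–C10 bond and the quaternary centre are formed cis to the C4 oxygen by the tether, and the α-formyl radical at C5 is reduced by the tin hydride from the face remote from the SiMe2 group.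

Step 6
Reactants: 7 siloxane-bridged aldehyde
Product: 9 cis-fused lactol (C6 hemiacetal closed by the C10 oxygen; 2-OTBS; 4-OH free), via hydroxy aldehyde 8 (not isolated)
Conditions: 30% H2O2, KF, KHCO3, THF/MeOH, rt
Reagents that add atoms: hydrogen peroxide, OO
Why: Tamao–Fleming oxidation turns the C10–Si bond into C10–OH and frees the C4 hydroxyl, and the C10 hydroxyl then closes onto the C6 aldehyde as a five-membered lactol that can only be cis-fused, so any C5 epimer is drained through the enolisable aldehyde into the required all-cis arrangement (stereoconvergent ring–chain tautomerism).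

Step 7
Reactants: 9 cis-fused lactol; 10 propargyl bromide
Product: 12 homopropargylic triol (6R; 4-OH, 6-OH and 10-OH free; 2-OTBS), via allenylmagnesium bromide 11 (not isolated)
Conditions: 10, Mg, HgCl2 (cat.), Et2O, 0 °C; then 9, THF, −78 → 0 °C
Reagents that add atoms: none
Why: The lactol opens to the magnesium alkoxide of hydroxy aldehyde 8, the allenyl Grignard reagent adds with SE2' transposition to give the homopropargylic alcohol, and the C4 magnesium alkoxide chelates the aldehyde (six-membered 1,3-chelate, Cram-chelate model) so that attack comes from the side of H5 and anti to C1, which sets 6R.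

Step 8
Reactants: 12 homopropargylic triol
Product: 14 Z-iodoalkene triol (C7 and iodine cis on C8=C9), via cyclic alkenylalane 13 (not isolated)
Conditions: Me3Al, Cp2ZrCl2 (cat.), ClCH2CH2Cl, 0 °C → rt; AlCl3 (cat.), 50 °C; then I2, THF, −30 → 0 °C
Reagents that add atoms: trimethylaluminium, C[Al](C)C; iodine, II
Why: Zirconium-catalysed methylalumination (Negishi carboalumination) places CH3 on C8 and aluminium on C9, and on warming the first-formed syn adduct isomerises to the six-membered alkoxide chelate 13 (anti-carbometalation of homopropargylic alcohols), so that iodinolysis with retention gives the Z iodoalkene in which C7 and iodine are cis, as the ring closure requires.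

Step 9
Reactants: 14 Z-iodoalkene triol
Product: 15 tris(triethylsilyl) ether (4-OTES, 6-OTES, 10-OTES; 2-OTBS)
Conditions: TESOTf, 2,6-lutidine, CH2Cl2, −78 → 0 °C
Reagents that add atoms: triethylsilyl trifluoromethanesulfonate, CC[Si](CC)(CC)OS(=O)(=O)C(F)(F)F
Why: Exhaustive silyl ether formation masks the C6 and C10 hydroxyls and also the tertiary C4 hydroxyl, which would otherwise trap the coming C10 aldehyde as a bridged lactol.

Step 10
Reactants: 15 tris(triethylsilyl) ether
Product: 16 iodoalkene aldehyde (C10 formyl on C1; 4-OTES, 6-OTES, 2-OTBS)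
Conditions: (COCl)2, DMSO, CH2Cl2, −78 → −30 °C; Et3N, → 0 °C
Reagents that add atoms: none
Why: Under Swern conditions a primary triethylsilyl ether is cleaved by the chlorosulfonium reagent and oxidised in the same flask while secondary and tertiary silyl ethers stay (selective oxidative deprotection), and the resulting neopentyl aldehyde has no α-hydrogen to epimerise.

Step 11
Reactants: 16 iodoalkene aldehyde
Product: 18 cis-fused cycloheptenol (ring B closed; C8=C9; 10-OH free and syn to the angular methyl; 4-OTES, 6-OTES, 2-OTBS), via alkenylchromium dichloride 17 (not isolated)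
Conditions: CrCl2 (excess), NiCl2 (cat.), degassed DMSO/THF, rt, 0.005 M
Reagents that add atoms: none
Why: Zerovalent nickel, formed from NiCl2 by divalent chromium, inserts into the C9–I bond, the alkenyl group is passed with retention of the Z geometry to trivalent chromium, and alkenylchromium 17 adds to the C10 aldehyde; the closest known reaction type is the intramolecular Nozaki–Hiyama–Kishi coupling used to close medium and large rings from iodoalkene aldehydes. Ring B closes in the 7-exo-trig mode by forming the C9–C10 bond, with the cis ring fusion already fixed at C1 and C5. The new C10 stereocentre is controlled by the quaternary C1: for ring B to lie outside ring A, C9 has to attack anti to the C1–C2 bond, and of the two carbonyl rotamers the one that turns the oxygen and its chromium outward, between the angular methyl and C2, is preferred over the one that buries them in the concave face under ring A, which gives the 10-hydroxyl syn to the angular methyl. The step needs chemoselectivity for the aldehyde (alkenylchromium reagents tolerate silyl ethers, and the aldehyde is neopentyl and cannot enolise), retention of the Z alkene (secured by the configurational stability of the alkenylchromium) and cyclisation instead of oligomerisation (secured by high dilution and by the cis arrangement of the two arms on ring A). In one operation the ring is closed, C10 is set, and the C8=C9 alkene is left exactly where the epoxide must go, next to a free allylic hydroxyl that will steer the oxidant.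

Step 12
Reactants: 18 cis-fused cycloheptenol
Product: 19 ene-diol (6-OH and 10-OH free; 4-OTES, 2-OTBS)
Conditions: PPTS (cat.), MeOH/CH2Cl2, 0 °C
Reagents that add atoms: none
Why: Acid-catalysed methanolysis removes the secondary triethylsilyl ether at C6 well before the hindered tertiary TES ether at C4 and the TBS ether at C2 (graded lability of silyl ethers), which exposes exactly the two hydroxyls that become esters.

Step 13
Reactants: 19 ene-diol
Product: 20 epoxy diol (8,9-epoxide cis to the 6-OH and 10-OH; 4-OTES, 2-OTBS)
Conditions: VO(acac)2 (cat.), t-BuOOH, CH2Cl2, 0 °C → rt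
Reagents that add atoms: tert-butyl hydroperoxide, CC(C)(C)OO
Why: Vanadium-catalysed hydroxyl-directed epoxidation delivers the peroxide oxygen syn to the C10 allylic hydroxyl, reinforced by the C6 homoallylic hydroxyl on the same face, which gives the 8,9-epoxide cis to both oxygens and sets C8 and C9.

Step 14
Reactants: 20 epoxy diol; 21 angelic acid
Product: 23 6,10-bis-angelate (4-OTES, 2-OTBS), via mixed anhydride 22 (not isolated)
Conditions: 21 (excess, at least two equivalents), 2,4,6-Cl3C6H2COCl, Et3N, toluene, rt; then 20, toluene, 75 °C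
Reagents that add atoms: angelic acid (second equivalent of 21, for the second ester), C/C=C(/C)C(=O)O
Why: Two equivalents of angelic acid are converted into the mixed anhydride 22, and each of the two free secondary hydroxyls (O6 and O10) takes one angeloyl group from it without a nucleophilic catalyst (Yamaguchi-type esterification), which should avoid the amine-triggered Z-to-E isomerisation to tiglate, while the silylated C2 and C4 oxygens cannot react.

Step 15
Reactants: 23 6,10-bis-angelate
Product: 24 (1R,2S,4S,5R,6R,8S,9R,10R)-6,10-bis(angeloyloxy)-8,9-epoxydaucane-2,4-diol (cis ring fusion)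
Conditions: HF·pyridine, pyridine, THF, 0 °C → rt
Reagents that add atoms: none
Why: Buffered fluoride cleaves the TBS ether at C2 and the TES ether at C4 (fluoride-mediated desilylation) under conditions mild enough for the epoxide and the two Z-enoates, which gives the target.

**Compound list**

1 | (R)-(−)-terpinen-4-ol | CC1=CC[C@@](O)(C(C)C)CC1 | starting material
2 | (1S,5S)-2-methyl-5-(propan-2-yl)cyclohex-2-ene-1,5-diol | CC1=CC[C@@](O)(C(C)C)C[C@@H]1O | intermediate
3 | (1S,5S)-5-[(tert-butyldimethylsilyl)oxy]-4-methyl-1-(propan-2-yl)cyclohex-3-en-1-ol | CC1=CC[C@@](O)(C(C)C)C[C@@H]1O[Si](C)(C)C(C)(C)C | intermediate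
4 | keto aldehyde: 5-[(tert-butyldimethylsilyl)oxy]-3-hydroxy-6-oxo-3-(propan-2-yl)heptanal, configuration as in 3 | CC(=O)[C@@H](O[Si](C)(C)C(C)(C)C)C[C@](O)(C(C)C)CC=O | intermediate
5 | (3S,5S)-3-[(tert-butyldimethylsilyl)oxy]-5-hydroxy-2-methyl-5-(propan-2-yl)cyclopent-1-ene-1-carbaldehyde | CC1=C(C=O)[C@@](O)(C(C)C)C[C@@H]1O[Si](C)(C)C(C)(C)C | intermediate
6 | C4 (bromomethyl)dimethylsilyl ether of enal 5 | CC1=C(C=O)[C@@](O[Si](C)(C)CBr)(C(C)C)C[C@@H]1O[Si](C)(C)C(C)(C)C | intermediate
7 | siloxane-bridged aldehyde (C4–O–SiMe2–CH2–C1 bridge; 5-formyl; 2-OTBS) | O=C[C@H]1[C@@]2(C)C[Si](C)(C)O[C@]1(C(C)C)C[C@@H]2O[Si](C)(C)C(C)(C)C | intermediate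
8 | hydroxy aldehyde (1-hydroxymethyl, 5-formyl, 4-OH, 2-OTBS, all cis on ring A) | O=C[C@H]1[C@@](C)(CO)[C@@H](O[Si](C)(C)C(C)(C)C)C[C@]1(O)C(C)C | intermediate
9 | cis-fused lactol (C6 hemiacetal closed by the C10 oxygen) | OC1OC[C@@]2(C)[C@@H](O[Si](C)(C)C(C)(C)C)C[C@](O)(C(C)C)[C@@H]12 | intermediate
10 | propargyl bromide | C#CCBr | starting material
11 | allenylmagnesium bromide | C=C=C[Mg]Br | intermediate
12 | homopropargylic triol (6R) | C#CC[C@@H](O)[C@H]1[C@@](C)(CO)[C@@H](O[Si](C)(C)C(C)(C)C)C[C@]1(O)C(C)C | intermediate
13 | cyclic alkenylalane (six-membered C9–Al–O6 chelate, other hydroxyls as dimethylaluminium alkoxides) | C[Al]1O[C@H](CC(C)=C1)[C@H]1[C@@](C)(CO[Al](C)C)[C@@H](O[Si](C)(C)C(C)(C)C)C[C@]1(O[Al](C)C)C(C)C | intermediate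
14 | Z-iodoalkene triol | I/C=C(/C)C[C@@H](O)[C@H]1[C@@](C)(CO)[C@@H](O[Si](C)(C)C(C)(C)C)C[C@]1(O)C(C)C | intermediate
15 | tris(triethylsilyl) ether of 14 | I/C=C(/C)C[C@@H](O[Si](CC)(CC)CC)[C@H]1[C@@](C)(CO[Si](CC)(CC)CC)[C@@H](O[Si](C)(C)C(C)(C)C)C[C@]1(O[Si](CC)(CC)CC)C(C)C | intermediate
16 | iodoalkene aldehyde (C10 formyl) | I/C=C(/C)C[C@@H](O[Si](CC)(CC)CC)[C@H]1[C@@](C)(C=O)[C@@H](O[Si](C)(C)C(C)(C)C)C[C@]1(O[Si](CC)(CC)CC)C(C)C | intermediate
17 | alkenylchromium dichloride | Cl[Cr](Cl)/C=C(/C)C[C@@H](O[Si](CC)(CC)CC)[C@H]1[C@@](C)(C=O)[C@@H](O[Si](C)(C)C(C)(C)C)C[C@]1(O[Si](CC)(CC)CC)C(C)C | intermediate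
18 | cis-fused cycloheptenol (dauc-8-ene; 10-OH; 4,6-di-OTES; 2-OTBS) | CC[Si](CC)(CC)O[C@@H]1CC(C)=C[C@H](O)[C@@]2(C)[C@@H](O[Si](C)(C)C(C)(C)C)C[C@](O[Si](CC)(CC)CC)(C(C)C)[C@@H]12 | intermediate
19 | ene-diol (6-OH, 10-OH; 4-OTES; 2-OTBS) | O[C@@H]1CC(C)=C[C@H](O)[C@@]2(C)[C@@H](O[Si](C)(C)C(C)(C)C)C[C@](O[Si](CC)(CC)CC)(C(C)C)[C@@H]12 | intermediate
20 | epoxy diol (8,9-epoxide cis to 6-OH and 10-OH) | O[C@@H]1C[C@]2(C)O[C@@H]2[C@H](O)[C@@]2(C)[C@@H](O[Si](C)(C)C(C)(C)C)C[C@](O[Si](CC)(CC)CC)(C(C)C)[C@@H]12 | intermediate
21 | angelic acid, (Z)-2-methylbut-2-enoic acid | C/C=C(/C)C(=O)O | starting material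
22 | angelic 2,4,6-trichlorobenzoic anhydride | C/C=C(/C)C(=O)OC(=O)c1c(Cl)cc(Cl)cc1Cl | intermediate
23 | 6,10-bis-angelate (4-OTES, 2-OTBS) | C/C=C(/C)C(=O)O[C@@H]1C[C@]2(C)O[C@@H]2[C@H](OC(=O)/C(C)=C\C)[C@@]2(C)[C@@H](O[Si](C)(C)C(C)(C)C)C[C@](O[Si](CC)(CC)CC)(C(C)C)[C@@H]12 | intermediate
24 | (1R,2S,4S,5R,6R,8S,9R,10R)-6,10-bis(angeloyloxy)-8,9-epoxydaucane-2,4-diol | C/C=C(/C)C(=O)O[C@@H]1C[C@]2(C)O[C@@H]2[C@H](OC(=O)/C(C)=C\C)[C@@]2(C)[C@@H](O)C[C@](O)(C(C)C)[C@@H]12 | target

**Step count and risks**

Total step count: 15.
Longest linear sequence: 15 steps (1 → 24); 10 and 21 are bought.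

The three steps most likely to fail:

Step 11. Closure of the seven-membered ring may lose to oligomerisation or to protonation of the alkenylchromium, and the facial selectivity at C10 may be poor.

Step 8. The chelation-driven isomerisation of the first-formed syn adduct may stall, or the silyl ether may be lost, because three hydroxyls tie up the aluminium during the Lewis-acidic heating. The fallback builds the iodoalkene before the Tamao–Fleming oxidation, when a single hydroxyl is present, and sets C6 by reagent control instead of by the chelate. It sets out from siloxane-bridged aldehyde 7. Catalytic asymmetric propargylation (allenylboronic acid pinacol ester, chiral phosphoric acid, toluene) gives the siloxane homopropargylic alcohol F1. Methylalumination, isomerisation and iodinolysis on this mono-alcohol give the siloxane Z-iodoalkene F2. Oxidation with H2O2, KF and KHCO3 then frees the C4 and C10 hydroxyls and comes back to the route at 14.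

Step 14. The angeloyl group may isomerise from Z to E during activation, the neopentyl C10 hydroxyl next to the epoxide may acylate incompletely, and base may cause epoxide migration. The fallback acylates with a saturated acid and builds the Z double bonds afterwards. It sets out from epoxy diol 20. Esterification of both hydroxyls with 2-[bis(2,2,2-trifluoroethoxy)phosphoryl]propanoic acid (two equivalents or more, DCC, DMAP, CH2Cl2) gives the bis(phosphonopropionate) F3. A double Still–Gennari olefination (KHMDS, 18-crown-6, THF, −78 °C, then acetaldehyde) forms both Z-2-methylbut-2-enoates and comes back to the route at 23.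

**Further compounds**

F1 | step 8 | siloxane homopropargylic alcohol (6R) | C#CC[C@@H](O)[C@H]1[C@@]2(C)C[Si](C)(C)O[C@]1(C(C)C)C[C@@H]2O[Si](C)(C)C(C)(C)C
F2 | step 8 | siloxane Z-iodoalkene | I/C=C(/C)C[C@@H](O)[C@H]1[C@@]2(C)C[Si](C)(C)O[C@]1(C(C)C)C[C@@H]2O[Si](C)(C)C(C)(C)C
F3 | step 14 | 6,10-bis{2-[bis(2,2,2-trifluoroethoxy)phosphoryl]propanoate} of 20 | CC(C(=O)O[C@@H]1C[C@]2(C)O[C@@H]2[C@H](OC(=O)C(C)P(=O)(OCC(F)(F)F)OCC(F)(F)F)[C@@]2(C)[C@@H](O[Si](C)(C)C(C)(C)C)C[C@](O[Si](CC)(CC)CC)(C(C)C)[C@@H]12)P(=O)(OCC(F)(F)F)OCC(F)(F)F
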